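Assumption (remark on the chemistry): the α-chloro ketone is carried as the racemate, because the C8 radical made from it is planar, and the enzyme of step 11 is taken to be a flavin ene-reductase variant found by screening and directed evolution against compound 15.

## Analysis of the target

Compound 18 is an aryltetralin (a 2,7'-cyclolignan). Ring A (C1–C6; methoxy groups at C3 and C5, hydroxyl at C4, hydrogen at C6) is fused through C1 and C2 to the carbocyclic ring B (C1, C2, C7', C8', C8, C7). C7' carries the 4-hydroxy-3-methoxyphenyl ring, C8' and C8 each carry one methyl group (C9', C9), and C7 is a plain benzylic methylene. The three stereocentres are contiguous (7'R, 8R, 8'R): the aryl group at C7' is trans to the C8' methyl, and the two methyl groups are cis to each other. None of the centres carries a heteroatom, and C7' is a crowded diarylmethine beside the C3 methoxy group that cannot be epimerised once made. The pattern is hard because it is not the all-trans arrangement that equilibration gives, and because a reagent that delivers hydrogen to a planar C7' normally arrives anti to the C8' methyl and so gives the cis aryl/methyl relation. The sensitive groups are the two phenols (the 4'-hydroxyl is para to C7', so oxidation leads towards a quinone methide) and the electron-rich rings. The strategy rests on two features. C8 lies next to benzylic C7, where a ketone can be placed and later removed, so C8 can be made a radical site. C7' bears two aryl rings, so a C7'=C8' double bond is a 1,1-diarylpropene whose C8' end can accept a C8 radical, close ring B and leave a diaryl-stabilised radical at C7' for a final hydrogen transfer.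

## Retrosynthetic reasoning

**18 back to 16 (oxygen written onto C7).** No C–C bond is cut. A C7 carbonyl is added because only a ketone there makes C8 a position at which a radical can be generated. The price is two closing steps: reduction of 16 to carbinol 17 and ionic deoxygenation of 17 to 18. Both must leave C8 alone, which is enolisable in 16 and sits next to a cation in the step from 17.

**16 back to 15 (C8–C8' cut, ring B opened).** This is the one ring-B bond whose cleavage leaves both aryl rings, both methyl groups and every carbon in a single chain without a stereocentre that matters. C8 becomes a chlorine-bearing carbon beside the ketone, and C7'/C8' become a double bond. Cutting C2–C7' or C1–C7 instead would lead to cationic or acylative closures that need C8 and C8' set beforehand. What is gained is ring B and all three stereocentres in one step. The forward reaction must make the C8 radical, close at C8' and not at C7', place the methyl groups cis, and deliver hydrogen to C7' on the face of the C8' methyl. That control is handed to an ene-reductase under visible light.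

**15 back to 12 (C8–Cl and two O–Si bonds).** Chlorine is introduced late, on the lithium enolate 13 of ketone 12, to give 14, because an α-chloro ketone would not survive the base and palladium of the fragment coupling. The phenols are freed only after that (14 to 15), since free phenols would compete in the chlorination. Silyl ethers are used because their removal needs neither acid, which would isomerise the diarylpropene, nor hydrogenation.

**12 back to 6 and 11 (C2–C7' cut).** This bond joins ring A to the alkene carbon, and cutting it gives two fragments of similar size: aryl bromide 6 and alkenylboronate 11. A cross-coupling that retains alkene geometry carries the geometry of 11 into 12. The single Z geometry of 15 is therefore fixed before the fragments meet and does not depend on a dehydration, which would give both isomers.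

**11 back to 7 (C–B and C–O bonds).** Boronate 11 comes from enol triflate 10, and 10 from ketone 8 through its Z enolate 9; ketone 8 is the silyl ether of 7. The enolate geometry (methyl cis to oxygen), which aryl ethyl ketones adopt reliably, is the source of the alkene geometry of everything downstream.

**6 back to 1 and 4 (C7–C8 cut).** The propionyl group is built by adding 4 to aldehyde 3 and oxidising carbinol 5. Aldehyde 3 is the silyl ether of bromophenol 2, and 2 comes from 1 by bromination at one of its two equivalent free ring positions. The bromine marks C2 and the formyl carbon is C7.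

## Alternatives that were turned down

**Alternative 1:** The cut is at C7'–C8', made by a [3,3] shift that also breaks the C7–O bond of a ring-A-fused lactone. In the forward direction the enolate of isochromanone A1 is O-silylated and rearranges (Ireland–Claisen ring contraction) through the boat-shaped transition state that the ring imposes. The product is dihydronaphthalene acid A2, with C8' as in the target and the carboxyl group cis to the C8' methyl.
- For it: the reaction type is known, and chirality is transferred from a single carbinol centre (C7) that standard asymmetric methods can set. On precedent it is clearly stronger than the chosen key step.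
- Against it: A2 has a carboxyl group where the guaiacyl ring must stand and a C7=C8 double bond where the third stereocentre must be. It therefore needs a decarboxylative sp3–sp2 arylation at a hindered benzylic carbon beside the C3 methoxy group. That reaction runs through a radical, so the C7' configuration just made is lost and must be set again. It also needs a hydrogenation whose face selectivity at C8 depends on what stands at C7' at that moment. Making A1 in enantiopure form adds further steps.
- Comparison: it secures one centre of three with little risk per step, but it is longer. The chosen route has both rings and both methyl groups in place at the key step and aims at all three centres at once.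

**Alternative 2:** The cut is through C7–C8 and C7'–C8' together, a [4+2] disconnection of ring B. Heating benzocyclobutenone ketal A3 opens the four-membered ring to an o-quinodimethane. This adds to the menthol-derived butenolide A4 on the face away from the alkoxy group and gives the cis-fused adduct A5.
- For it: two C–C bonds and ring B form in one convergent thermal step of a known type. The cis ring fusion delivers exactly the cis relation of C8 and C8', which the chosen route has to obtain from the protein. On this point and on precedent Alternative 2 is stronger.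
- Against it: C9 and C9' arrive as an acetal carbon and a lactone carbonyl, and both must be taken down to methyl groups. C7' arrives as a ketal, so the guaiacyl ring must be added to the derived ketone and the tertiary benzylic alcohol deoxygenated. Hydride then enters anti to the C8' substituent, which is the intrinsic preference that gives the wrong C7' epimer. C8' beside the unmasked C7' ketone can also epimerise.
- Comparison: the sequence after the key step is long and leaves the hardest centre open. The chosen strategy addresses C7' directly and needs only the removal of one ketone afterwards.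

**Alternative 3:** The cuts are at C8–C9 and C1–C7, so ring B is closed last at an aryl–alkyl bond. Zirconium-catalysed asymmetric methylalumination of the vinyl group of bromide A6 places methyl on C8 and the metal on C7. Transmetalation and palladium-catalysed coupling with the C1 bromide then give A7, the dibenzyl ether of the target.
- For it: A7 is one debenzylation from the target and there is no ketone to remove, so its endgame is shorter and safer than that of the chosen route. Both bond formations are known reaction types.
- Against it: A6 must already hold C7' and C8' in the trans relation and in enantiopure form. The hardest part of the problem is thus moved into the preparation of the substrate, which needs its own asymmetric sequence. The catalyst must set C8 next to an allylic stereocentre bearing a bulky diarylmethyl group (matched or mismatched), and methyl transfer is the least selective member of this reaction family. The organoaluminium step must also tolerate an aryl bromide and two benzyl ethers.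
- Comparison: it is longer overall and splits stereocontrol over several operations. The chosen route offers three centres from a stereochemically trivial precursor in one step, at the price of an undemonstrated enzymatic selectivity.

Key step: step 11

## Route

Step 1
Reactants: 1 syringaldehyde
Product: 2 2-bromo-4-hydroxy-3,5-dimethoxybenzaldehyde
Conditions: Br2 (1 equiv), NaOAc, AcOH, rt
Reagents that add atoms: bromine, BrBr
Why: Electrophilic aromatic bromination; the only free ring positions (C2 and C6, equivalent) are ortho and para to the two methoxy groups, so one equivalent of bromine should give the 2-bromo compound while NaOAc takes up the acid.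

Step 2
Reactants: 2 2-bromo-4-hydroxy-3,5-dimethoxybenzaldehyde
Product: 3 2-bromo-3,5-dimethoxy-4-[(triisopropylsilyl)oxy]benzaldehyde
Conditions: chlorotriisopropylsilane, imidazole, DMF, 40 °C
Reagents that add atoms: chlorotriisopropylsilane, CC(C)[Si](Cl)(C(C)C)C(C)C
Why: Silylation of the phenol; the triisopropylsilyl ether should withstand the Grignard, enolate and basic palladium steps and is removed later by fluoride without acid, which the diarylpropene would not tolerate.

Step 3
Reactants: 3 2-bromo-3,5-dimethoxy-4-[(triisopropylsilyl)oxy]benzaldehyde; 4 ethylmagnesium bromide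
Product: 5 1-{2-bromo-3,5-dimethoxy-4-[(triisopropylsilyl)oxy]phenyl}propan-1-ol (racemic)
Conditions: EtMgBr, THF, −40 to 0 °C; aq NH4Cl
Reagents that add atoms: ethylmagnesium bromide (4), CC[Mg]Br
Why: Grignard addition to the aldehyde carbon (C7), which brings in C8 and C9; at low temperature EtMgBr does not exchange with the aryl bromide.

Step 4
Reactants: 5 1-{2-bromo-3,5-dimethoxy-4-[(triisopropylsilyl)oxy]phenyl}propan-1-ol
Product: 6 1-{2-bromo-3,5-dimethoxy-4-[(triisopropylsilyl)oxy]phenyl}propan-1-one
Conditions: Dess–Martin periodinane, CH2Cl2, rt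
Reagents that add atoms: none
Why: Dess–Martin oxidation of the secondary benzylic alcohol to the aryl ethyl ketone; the neutral conditions leave the silyl ether and the bromide untouched.

Step 5
Reactants: 7 1-(4-hydroxy-3-methoxyphenyl)propan-1-one
Product: 8 1-{3-methoxy-4-[(triisopropylsilyl)oxy]phenyl}propan-1-one
Conditions: chlorotriisopropylsilane, imidazole, DMF, rt
Reagents that add atoms: chlorotriisopropylsilane, CC(C)[Si](Cl)(C(C)C)C(C)C
Why: Silylation of the phenol, so that enolisation and triflation in step 6 act on the ketone only.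

Step 6
Reactants: 8 1-{3-methoxy-4-[(triisopropylsilyl)oxy]phenyl}propan-1-one
Product: 10 (Z)-1-{3-methoxy-4-[(triisopropylsilyl)oxy]phenyl}prop-1-en-1-yl trifluoromethanesulfonate, via potassium (Z)-enolate 9 (not isolated)
Conditions: KN(SiMe3)2, THF, −78 °C; then PhNTf2, −78 to 0 °C
Reagents that add atoms: N-phenylbis(trifluoromethanesulfonimide), FC(F)(F)S(=O)(=O)N(c1ccccc1)S(=O)(=O)C(F)(F)F
Why: Kinetic deprotonation of an aryl ethyl ketone should give the Z enolate, since the E enolate would press the methyl group against the aryl ring; O-triflation fixes this geometry with the triflate cis to the methyl group.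

Step 7
Reactants: 10 (Z)-1-{3-methoxy-4-[(triisopropylsilyl)oxy]phenyl}prop-1-en-1-yl trifluoromethanesulfonate
Product: 11 2-[(E)-1-{3-methoxy-4-[(triisopropylsilyl)oxy]phenyl}prop-1-en-1-yl]-4,4,5,5-tetramethyl-1,3,2-dioxaborolane
Conditions: bis(pinacolato)diboron, PdCl2(PPh3)2 (cat.), PPh3, KOPh, toluene, 50 °C
Reagents that add atoms: bis(pinacolato)diboron, CC1(C)OB(OC1(C)C)B1OC(C)(C)C(C)(C)O1
Why: Miyaura borylation of an alkenyl triflate, which retains the alkene geometry (boron cis to the methyl group); the descriptor changes from Z to E only because boron ranks below the aryl carbon.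

Step 8
Reactants: 6 1-{2-bromo-3,5-dimethoxy-4-[(triisopropylsilyl)oxy]phenyl}propan-1-one; 11 2-[(E)-1-{3-methoxy-4-[(triisopropylsilyl)oxy]phenyl}prop-1-en-1-yl]-4,4,5,5-tetramethyl-1,3,2-dioxaborolane
Product: 12 1-{3,5-dimethoxy-2-[(Z)-1-{3-methoxy-4-[(triisopropylsilyl)oxy]phenyl}prop-1-en-1-yl]-4-[(triisopropylsilyl)oxy]phenyl}propan-1-one
Conditions: Pd(OAc)2 (cat.), SPhos, K3PO4, toluene/H2O, 80 °C
Reagents that add atoms: none
Why: Suzuki–Miyaura coupling that forms the C2–C7' bond; the ortho acyl group activates the C–Br bond for oxidative addition and the bulky electron-rich biaryl phosphine is chosen for the doubly ortho-substituted bromide. The coupling retains the alkene geometry, so the methyl group ends cis to ring A (Z).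

Step 9
Reactants: 12 1-{3,5-dimethoxy-2-[(Z)-1-{3-methoxy-4-[(triisopropylsilyl)oxy]phenyl}prop-1-en-1-yl]-4-[(triisopropylsilyl)oxy]phenyl}propan-1-one
Product: 14 2-chloro-1-{3,5-dimethoxy-2-[(Z)-1-{3-methoxy-4-[(triisopropylsilyl)oxy]phenyl}prop-1-en-1-yl]-4-[(triisopropylsilyl)oxy]phenyl}propan-1-one (racemic), via lithium enolate 13 (not isolated)
Conditions: LiN(SiMe3)2, THF, −78 °C; enolate added to N-chlorosuccinimide in THF, −78 °C
Reagents that add atoms: N-chlorosuccinimide, O=C1CCC(=O)N1Cl
Why: Deprotonation at C8, the only acidic C–H, followed by electrophilic chlorination of the enolate; at −78 °C the enolate is far more nucleophilic than the diarylpropene or the arenes, and inverse addition limits proton exchange and double chlorination. The new stereocentre is meant to be racemic.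

Step 10
Reactants: 14 2-chloro-1-{3,5-dimethoxy-2-[(Z)-1-{3-methoxy-4-[(triisopropylsilyl)oxy]phenyl}prop-1-en-1-yl]-4-[(triisopropylsilyl)oxy]phenyl}propan-1-one
Product: 15 2-chloro-1-{4-hydroxy-2-[(Z)-1-(4-hydroxy-3-methoxyphenyl)prop-1-en-1-yl]-3,5-dimethoxyphenyl}propan-1-one (racemic)
Conditions: Bu4NF, AcOH, THF, 0 °C; product kept cold and in the dark
Reagents that add atoms: none
Why: Fluoride cleavage of the two aryl silyl ethers; buffering with acetic acid keeps the medium near neutral, so that neither the α-chloro ketone (elimination, substitution) nor the alkene (acid-induced isomerisation) should be affected.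

Step 11
Reactants: 15 2-chloro-1-{4-hydroxy-2-[(Z)-1-(4-hydroxy-3-methoxyphenyl)prop-1-en-1-yl]-3,5-dimethoxyphenyl}propan-1-one
Product: 16 (2S,3S,4R)-6-hydroxy-4-(4-hydroxy-3-methoxyphenyl)-5,7-dimethoxy-2,3-dimethyl-3,4-dihydronaphthalen-1(2H)-one (the 7-oxo derivative of 18)
Conditions: engineered flavin-dependent ene-reductase (FMN-bound), NADP+ (cat.), glucose dehydrogenase, D-glucose, KH2PO4/K2HPO4 buffer pH 7 with 10% DMSO, cyan LEDs (about 500 nm), 25 °C, under N2
Reagents that add atoms: none
Why: Proposed new method: the reduced flavin of the ene-reductase forms a charge-transfer complex with the bound α-chloro ketone, and visible-light excitation passes one electron into the C–Cl bond, which breaks to give a planar C8 radical beside the C7 carbonyl, so both enantiomers of 15 converge. This electrophilic α-keto radical adds to C8' of the electron-rich 1,1-diarylpropene and closes ring B in the 6-endo-trig mode; the 5-exo alternative would attack the fully substituted C7' and forgo the diaryl-stabilised radical. The C7' radical is then quenched by hydrogen-atom transfer from the flavin semiquinone, and the oxidised flavin is reduced again by NADPH, which glucose dehydrogenase and glucose recycle. The closest known reaction type is the photoenzymatic reductive cyclisation of α-chloro amides and the hydroalkylation of alkenes with α-halo carbonyl compounds by flavin ene-reductases, which also end with an enzyme-controlled hydrogen transfer; a 6-endo closure of an aryl ketone onto a diarylalkene is not among the known cases. C8 and C8' are set together in the C–C bond-forming step by the conformation in which the pocket holds the radical and the Z alkene (methyl groups cis), and C7' is set by the face from which the semiquinone N5–H delivers hydrogen (syn to the C8' methyl). The step needs 6-endo regioselectivity, which the substitution pattern of the alkene secures, and it needs control of both diastereofaces and of the absolute sense, which nothing in the substrate secures and which must come from the protein. The single Z geometry and the two phenols of 15 offer the enzyme one defined, compact, hydrogen-bonding substrate, and cyan light is chosen because the 4-hydroxyphenacyl chloride chromophore of 15 absorbs only in the near ultraviolet, where a photo-Favorskii side reaction would be possible.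

Step 12
Reactants: 16 (2S,3S,4R)-6-hydroxy-4-(4-hydroxy-3-methoxyphenyl)-5,7-dimethoxy-2,3-dimethyl-3,4-dihydronaphthalen-1(2H)-one
Product: 17 (2S,3S,4R)-4-(4-hydroxy-3-methoxyphenyl)-5,7-dimethoxy-2,3-dimethyl-1,2,3,4-tetrahydronaphthalene-1,6-diol (both C1 epimers)
Conditions: NaBH4, CeCl3·7H2O, MeOH, −20 to 0 °C; aq NaHCO3; crude product used at once
Reagents that add atoms: none
Why: Luche reduction of the aryl ketone; CeCl3 activates the carbonyl so that hydride transfer should be fast at low temperature and near neutrality, which protects the enolisable C8 centre. The configuration of the new C7 carbinol does not matter, because the oxygen is removed in step 13.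

Step 13
Reactants: 17 (2S,3S,4R)-4-(4-hydroxy-3-methoxyphenyl)-5,7-dimethoxy-2,3-dimethyl-1,2,3,4-tetrahydronaphthalene-1,6-diol
Product: 18 (−)-(7'R,8R,8'R)-4,4'-dihydroxy-3,3',5-trimethoxy-2,7'-cyclolignan
Conditions: Et3SiH (excess), CF3CO2H, CH2Cl2, −20 to 0 °C
Reagents that add atoms: none
Why: Ionic deoxygenation; acid ionises the benzylic alcohol to a cation stabilised by the para hydroxyl group of ring A, and excess Et3SiH should deliver hydride to C7 before the cation loses the C8 proton at low temperature. C7 becomes a methylene group and C7', C8' and C8 are not touched.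

## Compound list

1 | syringaldehyde (4-hydroxy-3,5-dimethoxybenzaldehyde) | COc1cc(C=O)cc(OC)c1O | starting material
2 | 2-bromo-4-hydroxy-3,5-dimethoxybenzaldehyde | COc1cc(C=O)c(Br)c(OC)c1O | intermediate
3 | 2-bromo-3,5-dimethoxy-4-[(triisopropylsilyl)oxy]benzaldehyde | COc1cc(C=O)c(Br)c(OC)c1O[Si](C(C)C)(C(C)C)C(C)C | intermediate
4 | ethylmagnesium bromide | CC[Mg]Br | starting material
5 | 1-{2-bromo-3,5-dimethoxy-4-[(triisopropylsilyl)oxy]phenyl}propan-1-ol (racemic) | CCC(O)c1cc(OC)c(O[Si](C(C)C)(C(C)C)C(C)C)c(OC)c1Br | intermediate
6 | 1-{2-bromo-3,5-dimethoxy-4-[(triisopropylsilyl)oxy]phenyl}propan-1-one | CCC(=O)c1cc(OC)c(O[Si](C(C)C)(C(C)C)C(C)C)c(OC)c1Br | intermediate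
7 | 1-(4-hydroxy-3-methoxyphenyl)propan-1-one | CCC(=O)c1ccc(O)c(OC)c1 | starting material
8 | 1-{3-methoxy-4-[(triisopropylsilyl)oxy]phenyl}propan-1-one | CCC(=O)c1ccc(O[Si](C(C)C)(C(C)C)C(C)C)c(OC)c1 | intermediate
9 | potassium (Z)-1-{3-methoxy-4-[(triisopropylsilyl)oxy]phenyl}prop-1-en-1-olate | C/C=C(\[O-])c1ccc(O[Si](C(C)C)(C(C)C)C(C)C)c(OC)c1.[K+] | intermediate
10 | (Z)-1-{3-methoxy-4-[(triisopropylsilyl)oxy]phenyl}prop-1-en-1-yl trifluoromethanesulfonate | C/C=C(\OS(=O)(=O)C(F)(F)F)c1ccc(O[Si](C(C)C)(C(C)C)C(C)C)c(OC)c1 | intermediate
11 | 2-[(E)-1-{3-methoxy-4-[(triisopropylsilyl)oxy]phenyl}prop-1-en-1-yl]-4,4,5,5-tetramethyl-1,3,2-dioxaborolane | C/C=C(\B1OC(C)(C)C(C)(C)O1)c1ccc(O[Si](C(C)C)(C(C)C)C(C)C)c(OC)c1 | intermediate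
12 | 1-{3,5-dimethoxy-2-[(Z)-1-{3-methoxy-4-[(triisopropylsilyl)oxy]phenyl}prop-1-en-1-yl]-4-[(triisopropylsilyl)oxy]phenyl}propan-1-one | C/C=C(/c1ccc(O[Si](C(C)C)(C(C)C)C(C)C)c(OC)c1)c1c(OC)c(O[Si](C(C)C)(C(C)C)C(C)C)c(OC)cc1C(=O)CC | intermediate
13 | lithium (Z)-enolate of 12 | C/C=C(/c1ccc(O[Si](C(C)C)(C(C)C)C(C)C)c(OC)c1)c1c(OC)c(O[Si](C(C)C)(C(C)C)C(C)C)c(OC)cc1/C([O-])=C/C.[Li+] | intermediate
14 | 2-chloro-1-{3,5-dimethoxy-2-[(Z)-1-{3-methoxy-4-[(triisopropylsilyl)oxy]phenyl}prop-1-en-1-yl]-4-[(triisopropylsilyl)oxy]phenyl}propan-1-one (racemic) | C/C=C(/c1ccc(O[Si](C(C)C)(C(C)C)C(C)C)c(OC)c1)c1c(OC)c(O[Si](C(C)C)(C(C)C)C(C)C)c(OC)cc1C(=O)C(C)Cl | intermediate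
15 | 2-chloro-1-{4-hydroxy-2-[(Z)-1-(4-hydroxy-3-methoxyphenyl)prop-1-en-1-yl]-3,5-dimethoxyphenyl}propan-1-one (racemic at the chlorinated carbon) | C/C=C(/c1ccc(O)c(OC)c1)c1c(OC)c(O)c(OC)cc1C(=O)C(C)Cl | intermediate
16 | (2S,3S,4R)-6-hydroxy-4-(4-hydroxy-3-methoxyphenyl)-5,7-dimethoxy-2,3-dimethyl-3,4-dihydronaphthalen-1(2H)-one | COc1cc([C@@H]2c3c(cc(OC)c(O)c3OC)C(=O)[C@@H](C)[C@H]2C)ccc1O | intermediate
17 | (2S,3S,4R)-4-(4-hydroxy-3-methoxyphenyl)-5,7-dimethoxy-2,3-dimethyl-1,2,3,4-tetrahydronaphthalene-1,6-diol (both C1 epimers) | COc1cc([C@@H]2c3c(cc(OC)c(O)c3OC)C(O)[C@@H](C)[C@H]2C)ccc1O | intermediate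
18 | (−)-(7'R,8R,8'R)-4,4'-dihydroxy-3,3',5-trimethoxy-2,7'-cyclolignan; (6R,7R,8R)-8-(4-hydroxy-3-methoxyphenyl)-1,3-dimethoxy-6,7-dimethyl-5,6,7,8-tetrahydronaphthalen-2-ol | COc1cc([C@@H]2c3c(cc(OC)c(O)c3OC)C[C@@H](C)[C@H]2C)ccc1O | target

## Step count and least certain steps

Total: 13 steps. Longest linear sequence: 10 steps (steps 1–4 and 8–13, from 1); the branch from 7 has 3 steps (5–7).

**Step 11 (key step).** Three things are most likely to go wrong.
- Hydrogen may be transferred to the C8 radical before ring closure, because the hindered alkene may not sit close enough to C8 in the pocket.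
- Hydrogen may be delivered to C7' on the intrinsically preferred face anti to the C8' methyl, or the C–C bond may form with the methyl groups trans; either gives the wrong diastereomer.
- The bulky substrate may bind poorly, so that turnover is low.

Fallback, known chemistry throughout, from 1 back to the route at 18. Ring B is closed by a cationic Friedel–Crafts alkylation, in which ring A attacks a C7' benzylic cation and the aryl group takes the position trans to the C8' methyl, after C8 and C8' have been set under auxiliary control.
- Compound 1 is benzylated (BnBr, K2CO3, DMF) to 4-(benzyloxy)-3,5-dimethoxybenzaldehyde F1, reduced (NaBH4, MeOH) to [4-(benzyloxy)-3,5-dimethoxyphenyl]methanol F2 and converted (SOCl2, CH2Cl2) into 2-(benzyloxy)-5-(chloromethyl)-1,3-dimethoxybenzene F3. Magnesium in THF then gives [4-(benzyloxy)-3,5-dimethoxybenzyl]magnesium chloride F4.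
- Copper-mediated conjugate addition (CuBr·SMe2, THF/Me2S, −20 °C) of F4 to (4R)-3-[(2E)-but-2-enoyl]-4-phenyl-1,3-oxazolidin-2-one F5 is expected on the face away from the phenyl group. F5 is made from (R)-4-phenyloxazolidin-2-one, (E)-but-2-enoyl chloride, Et3N and LiCl. The adduct is (4R)-3-{(3R)-4-[4-(benzyloxy)-3,5-dimethoxyphenyl]-3-methylbutanoyl}-4-phenyl-1,3-oxazolidin-2-one F6, which sets C8.
- NaN(SiMe3)2 in THF at −78 °C gives the sodium (Z)-enolate of F6 F7. Methyl iodide attacks it anti to the phenyl group and gives (4R)-3-{(2R,3R)-4-[4-(benzyloxy)-3,5-dimethoxyphenyl]-2,3-dimethylbutanoyl}-4-phenyl-1,3-oxazolidin-2-one F8, which sets C8'.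
- LiBH4 removes the auxiliary and gives (2R,3R)-4-[4-(benzyloxy)-3,5-dimethoxyphenyl]-2,3-dimethylbutan-1-ol F9. Dess–Martin oxidation gives (2R,3R)-4-[4-(benzyloxy)-3,5-dimethoxyphenyl]-2,3-dimethylbutanal F10.
- Addition of [4-(benzyloxy)-3-methoxyphenyl]magnesium bromide F11 (from 1-(benzyloxy)-4-bromo-2-methoxybenzene and Mg) gives (2R,3R)-4-[4-(benzyloxy)-3,5-dimethoxyphenyl]-1-[4-(benzyloxy)-3-methoxyphenyl]-2,3-dimethylbutan-1-ol F12. Its mixed C7' configuration does not matter.
- BF3·OEt2 in CH2Cl2 at −78 to −20 °C ionises F12 and closes ring B to the 4,4'-di-O-benzyl ether of 18 F13, the same compound as A7. Hydrogenolysis (H2, Pd/C, EtOAc/EtOH) returns to the route at 18.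

**Step 8.** Transmetalation and reductive elimination at a bromide flanked by a methoxy and a propionyl group may be slow, so that protodeboronation of 11 and hydrodebromination of 6 outrun the coupling.

Fallback, from 3 and 11 back to the route at 12: the coupling is moved to the aldehyde stage, where the bromide has a smaller and more activating formyl neighbour and no enolisable ketone is present. Suzuki–Miyaura coupling of 3 with 11 gives 3,5-dimethoxy-2-[(Z)-1-{3-methoxy-4-[(triisopropylsilyl)oxy]phenyl}prop-1-en-1-yl]-4-[(triisopropylsilyl)oxy]benzaldehyde F14. Addition of 4 gives 1-{3,5-dimethoxy-2-[(Z)-1-{3-methoxy-4-[(triisopropylsilyl)oxy]phenyl}prop-1-en-1-yl]-4-[(triisopropylsilyl)oxy]phenyl}propan-1-ol F15, and Dess–Martin oxidation gives 12.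

**Step 9.** Proton exchange between product and enolate may lead to double chlorination, or the chlorinating agent may attack the electron-rich alkene or arenes.

Fallback, from 12 (through 13) back to the route at 14: electrophilic chlorine is replaced by nucleophilic chloride. Enolate 13 is oxidised with 2-(phenylsulfonyl)-3-phenyloxaziridine to 1-{3,5-dimethoxy-2-[(Z)-1-{3-methoxy-4-[(triisopropylsilyl)oxy]phenyl}prop-1-en-1-yl]-4-[(triisopropylsilyl)oxy]phenyl}-2-hydroxypropan-1-one F16. MsCl and Et3N give its methanesulfonate F17, and LiCl in DMF displaces the sulfonate beside the carbonyl to give 14.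

**Step 13.** The C7 cation may lose the C8 proton to give the C7=C8 alkene, and re-protonation would scramble C8; the para-hydroxybenzyl cation may also collapse to a quinone methide and oligomerise.

Fallback, from 17 back to the route at 18: a free cation is avoided. Ac2O and pyridine give the triacetate of 17 F18. Hydrogenolysis of the benzylic acetate at the metal surface (H2, Pd/C, EtOAc) gives the 4,4'-di-O-acetate of 18 F19, and K2CO3 in MeOH gives 18.

## Further compounds

F1 | step 11 | 4-(benzyloxy)-3,5-dimethoxybenzaldehyde | COc1cc(C=O)cc(OC)c1OCc1ccccc1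
F2 | step 11 | [4-(benzyloxy)-3,5-dimethoxyphenyl]methanol | COc1cc(CO)cc(OC)c1OCc1ccccc1
F3 | step 11 | 2-(benzyloxy)-5-(chloromethyl)-1,3-dimethoxybenzene | COc1cc(CCl)cc(OC)c1OCc1ccccc1
F4 | step 11 | [4-(benzyloxy)-3,5-dimethoxybenzyl]magnesium chloride | COc1cc(C[Mg]Cl)cc(OC)c1OCc1ccccc1
F5 | step 11 | (4R)-3-[(2E)-but-2-enoyl]-4-phenyl-1,3-oxazolidin-2-one | C/C=C/C(=O)N1[C@H](c2ccccc2)COC1=O
F6 | step 11 | (4R)-3-{(3R)-4-[4-(benzyloxy)-3,5-dimethoxyphenyl]-3-methylbutanoyl}-4-phenyl-1,3-oxazolidin-2-one | COc1cc(C[C@@H](C)CC(=O)N2[C@H](c3ccccc3)COC2=O)cc(OC)c1OCc1ccccc1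
F7 | step 11 | sodium (Z)-enolate of F6 | [Na+].COc1cc(C[C@@H](C)/C=C(\[O-])N2[C@H](c3ccccc3)COC2=O)cc(OC)c1OCc1ccccc1
F8 | step 11 | (4R)-3-{(2R,3R)-4-[4-(benzyloxy)-3,5-dimethoxyphenyl]-2,3-dimethylbutanoyl}-4-phenyl-1,3-oxazolidin-2-one | COc1cc(C[C@@H](C)[C@@H](C)C(=O)N2[C@H](c3ccccc3)COC2=O)cc(OC)c1OCc1ccccc1
F9 | step 11 | (2R,3R)-4-[4-(benzyloxy)-3,5-dimethoxyphenyl]-2,3-dimethylbutan-1-ol | COc1cc(C[C@@H](C)[C@@H](C)CO)cc(OC)c1OCc1ccccc1
F10 | step 11 | (2R,3R)-4-[4-(benzyloxy)-3,5-dimethoxyphenyl]-2,3-dimethylbutanal | COc1cc(C[C@@H](C)[C@@H](C)C=O)cc(OC)c1OCc1ccccc1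
F11 | step 11 | [4-(benzyloxy)-3-methoxyphenyl]magnesium bromide | COc1cc([Mg]Br)ccc1OCc1ccccc1
F12 | step 11 | (2R,3R)-4-[4-(benzyloxy)-3,5-dimethoxyphenyl]-1-[4-(benzyloxy)-3-methoxyphenyl]-2,3-dimethylbutan-1-ol (both C1 epimers) | COc1cc(C[C@@H](C)[C@@H](C)C(O)c2ccc(OCc3ccccc3)c(OC)c2)cc(OC)c1OCc1ccccc1
F13 | step 11 | 4,4'-di-O-benzyl ether of 18 (identical with A7) | COc1cc([C@@H]2c3c(cc(OC)c(OCc4ccccc4)c3OC)C[C@@H](C)[C@H]2C)ccc1OCc1ccccc1
F14 | step 8 | 3,5-dimethoxy-2-[(Z)-1-{3-methoxy-4-[(triisopropylsilyl)oxy]phenyl}prop-1-en-1-yl]-4-[(triisopropylsilyl)oxy]benzaldehyde | C/C=C(/c1ccc(O[Si](C(C)C)(C(C)C)C(C)C)c(OC)c1)c1c(OC)c(O[Si](C(C)C)(C(C)C)C(C)C)c(OC)cc1C=O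
F15 | step 8 | 1-{3,5-dimethoxy-2-[(Z)-1-{3-methoxy-4-[(triisopropylsilyl)oxy]phenyl}prop-1-en-1-yl]-4-[(triisopropylsilyl)oxy]phenyl}propan-1-ol (racemic) | C/C=C(/c1ccc(O[Si](C(C)C)(C(C)C)C(C)C)c(OC)c1)c1c(OC)c(O[Si](C(C)C)(C(C)C)C(C)C)c(OC)cc1C(O)CC
F16 | step 9 | 1-{3,5-dimethoxy-2-[(Z)-1-{3-methoxy-4-[(triisopropylsilyl)oxy]phenyl}prop-1-en-1-yl]-4-[(triisopropylsilyl)oxy]phenyl}-2-hydroxypropan-1-one (racemic) | C/C=C(/c1ccc(O[Si](C(C)C)(C(C)C)C(C)C)c(OC)c1)c1c(OC)c(O[Si](C(C)C)(C(C)C)C(C)C)c(OC)cc1C(=O)C(C)O
F17 | step 9 | methanesulfonate of F16 (racemic) | C/C=C(/c1ccc(O[Si](C(C)C)(C(C)C)C(C)C)c(OC)c1)c1c(OC)c(O[Si](C(C)C)(C(C)C)C(C)C)c(OC)cc1C(=O)C(C)OS(C)(=O)=O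
F18 | step 13 | triacetate of 17 (both C1 epimers) | COc1cc([C@@H]2c3c(cc(OC)c(OC(C)=O)c3OC)C(OC(C)=O)[C@@H](C)[C@H]2C)ccc1OC(C)=O
F19 | step 13 | 4,4'-di-O-acetate of 18 | COc1cc([C@@H]2c3c(cc(OC)c(OC(C)=O)c3OC)C[C@@H](C)[C@H]2C)ccc1OC(C)=O
A1 | alternative 1 | (1S)-6-(benzyloxy)-1-[(2E)-but-2-en-2-yl]-5,7-dimethoxy-1,4-dihydro-3H-isochromen-3-one | C/C=C(C)/[C@@H]1OC(=O)Cc2c(OC)c(OCc3ccccc3)c(OC)cc21
A2 | alternative 1 | 7-(benzyloxy)-6,8-dimethoxy-2,3-dimethyl-1,2-dihydronaphthalene-1-carboxylic acid (carboxyl cis to the C2 methyl) | OC(=O)[C@H]1c2c(cc(OC)c(OCc3ccccc3)c2OC)C=C(C)[C@H]1C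
A3 | alternative 2 | 4-(benzyloxy)-3,5,7,7-tetramethoxybicyclo[4.2.0]octa-1,3,5-triene | COC1(OC)Cc2cc(OC)c(OCc3ccccc3)c(OC)c21
A4 | alternative 2 | (5R)-5-{[(1R,2S,5R)-2-isopropyl-5-methylcyclohexyl]oxy}furan-2(5H)-one | O=C1C=C[C@H](O[C@@H]2C[C@H](C)CC[C@H]2C(C)C)O1
A5 | alternative 2 | cis-fused cycloadduct (C7' dimethyl ketal, C9' lactone carbonyl, C9 menthyl acetal) | COC1(OC)c2c(cc(OC)c(OCc4ccccc4)c2OC)C[C@@H]3[C@H]1C(=O)O[C@H]3O[C@@H]5C[C@H](C)CC[C@H]5C(C)C
A6 | alternative 3 | 2-(benzyloxy)-4-{(1R,2R)-1-[4-(benzyloxy)-3-methoxyphenyl]-2-methylbut-3-en-1-yl}-5-bromo-1,3-dimethoxybenzene | COc1cc([C@H](c2c(Br)cc(OC)c(OCc3ccccc3)c2OC)[C@H](C)C=C)ccc1OCc1ccccc1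
A7 | alternative 3 | 4,4'-di-O-benzyl ether of the target | COc1cc([C@@H]2c3c(cc(OC)c(OCc4ccccc4)c3OC)C[C@@H](C)[C@H]2C)ccc1OCc1ccccc1
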